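Compound numbers are those of the list after the steps; atoms are labelled C1–C8a (isochromenone) and C1'–C7' (side chain) as in the target.

## Analysis of the target

Target 33 is a 1,7,8,8a-tetrahydro-6H-isochromen-6-one. Carbocyclic ring A (C4a, C5, C6, C7, C8, C8a) is fused along C4a–C8a to pyran ring B (C1, O2, C3, C4, C4a, C8a), and C3 carries an (E)-alkenyl chain C1'–C7'. The six stereocentres form two triads. In ring A these are the tertiary carbinol C7 (S), the secondary carbinol C8 (R) and C8a (S), with the 7- and 8-hydroxyls trans and the 8-hydroxyl cis to the C1 methylene. In the chain they are the tertiary allylic carbinol C3' (R), C4' (R) and the methyl-bearing C5' (R), with the two oxygens syn in the zigzag. The planar unit O2–C3(=C4)–C1'=C2' separates the triads, so neither can steer the other and each needs its own source of chirality. The sensitive sites are the dienol ether (acid), the tertiary allylic alcohol at C3' (ionisation), the α-ketol C6/C7, the β-hydroxy ketone C6/C8 (retro-aldol) and C8a–H, which is vinylogously α to C6 (base). The difficulty lies in two quaternary carbinols each next to a secondary one, in the dense oxygenation of ring A, and in a push–pull chromophore that should be made late. The strategy rests on O2–C3=C4–C4a=C5–C6=O being a doubly vinylogous ester: read backwards, C4a is the β-carbon of a ring A enone and C3 is a ketone carbon that the C1 hydroxyl can trap.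

## Retrosynthetic reasoning

33 ⇒ 32. Only the four silyl ethers are removed at the end. The free tetrol has too many acidic and labile sites to survive C–C bond formation, and triethylsilyl ethers, even tertiary ones, come off under buffered conditions that the dienol ether tolerates.

32 ⇒ 16 + 27. O2–C3 and C4–C4a are cut. This is the one cut that follows the polarity of the vinylogous ester, separates the two stereotriads into fragments of similar size and touches no stereocentre. Forward, the methyl carbon (C4) of the enolate of 27 has to attack C4a of chloro enone 16 with loss of the halogen. The C1 oxygen then has to be unmasked alone, close onto C3 and dehydrate. Because the first-formed diketone 29 is a stronger carbon acid than 27, the enolate has to be used in twofold amount.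

16 ⇒ 15 ⇒ 14. The β-chloro enone comes from dione 15 by enol activation; the C6 carbonyl sits next to quaternary C7, so the less hindered oxygen on C4a should be the one replaced. Dione 15 is cut at C4a–C5, the only ring bond flanked by no stereocentre. Forward, the methyl ketone of 14, which has a single enolisable position, is acylated by its own N-methoxy-N-methylamide.

14 ⇒ 13 ⇒ 10 + 11. C6–C7 is cut. The tertiary carbinol C7 arises from methyl ketone 10 and an acetyl anion equivalent made from 11. The neighbouring C8 hydroxyl is left free as the anchor of a magnesium chelate, which has to deliver the nucleophile to the face of C8–H so that O7 and O8 end up syn. Silylation then gives 14.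

10 ⇒ 9 ⇒ 8 ⇒ 7. The C7 ketone and the C4a carboxyl are both traced to terminal alkenes. The isopropenyl and vinyl groups of 7 are inert placeholders during the aldol and are cleaved together to 8; oxidation to 9 and amidation follow. The price is the fragile β-hydroxy aldehyde 8, which is not stored.

7 ⇒ 6 ⇒ 5 ⇒ 3 + 4, and 3 ⇒ 1 + 2. C8–C8a is cut by an aldol between crotonyl imide 3 and aldehyde 4.

- In 3 the α-carbon becomes C8a, the vinyl group is latent C4a and the imide carbonyl is latent C1.
- In 4 the carbonyl becomes C8 and the isopropenyl group is latent C7 with its methyl.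

With this assignment the required relation (O8 anti to C1 along C7–C8–C8a–C4a) is a syn aldol, the dependable outcome for boron enolates of 3. The reverse assignment would need an anti aldol of a β-alkoxy enolate that eliminates. Reduction of 5 gives diol 6 and returns auxiliary 1; silylation of the primary hydroxyl gives 7.

27 ⇒ 25 + 26. C1'=C2' is cut. Ylide 26 brings C1', C3 and C4, and the olefination has to give the (E)-alkene on an aldehyde without α-hydrogen.

25 ⇒ 24 ⇒ 23 ⇒ 21 + 22. The aldehyde is a cleaved vinyl group. C2'–C3' is cut so that C3' is made by chelate-controlled addition of 22 to α-hydroxy ketone 21, the same reaction type that sets C7 in ring A.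

21 ⇒ 19 ⇒ 18 ⇒ 17. The ketone comes from amide 19 and 20, and 19 from hydroxy acid 18. D-Isoleucine 17 supplies C4' and C5'; the diazotisation has to proceed with retention at C4'.

## Alternatives that were turned down

Alternative 1: Ring A is cut at C4a–C8a, and the C1–O bond is traced to a dipole oxygen. Forward, aldoxime A2 is oxidised to the nitrile oxide at C4a, which adds across the C8a=C1 vinyl group and closes ring A and an isoxazoline together, giving A1.

- For: such intramolecular cycloadditions to six-membered rings are dependable, and C8a is created in the ring-forming step. The isoxazoline is a masked β-hydroxy ketone with its oxygen fixed on C4a by construction. On this point it is stronger than the chosen route, whose step 11 must tell the two carbonyls of dione 15 apart.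
- Against: A1 carries a C6 stereocentre that the target does not need and has no C4a=C5 unsaturation. After N–O cleavage, C5/C6 must be oxidised and the whole C3–C4 chain still attached to the C4a ketone, so the key step does not join the fragments. The 8,8a-cis relation depends on the facial bias of one allylic silyloxy group.
- Comparison: step 19 of the chosen route closes ring B and unites the fragments in one operation, which offsets the regiochemical question of step 11. Several further steps would separate A1 from the stage of 32.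

Alternative 2: The C6–C7 bond of ring A is cut in a late intermediate. Forward, a chiral N-heterocyclic carbene converts the C6 aldehyde of keto aldehyde A4 into an acyl anion equivalent that adds to the C7 methyl ketone, closing ring A and giving A3.

- For: it is the most direct plan on paper. The α-ketol is formed catalytically with the C7 hydroxyl free, C7 is catalyst-controlled, and only deprotection follows. In post-key-step count it equals the chosen route, and it is stronger in avoiding a tertiary silyl ether at C7.
- Against: the aldehyde of A4 ends a doubly vinylogous formate. It is deactivated towards carbene addition, and the derived intermediate can react as an extended enolate at C4a or C4 instead of at C6. C8a–H of A4 is vinylogously acidic under the basic conditions. The ketone carries an α-silyloxy stereocentre that may oppose the catalyst. Ring B and the full side chain must be carried into the riskiest step.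
- Comparison: the chosen strategy puts its risk on the union of two robust, separately made fragments by classical polar reactivity and sets C7 early by chelate control.

Alternative 3: The C7–C8 bond is traced to a 1,2-shift. Forward, a strong base deprotonates a C6 hydroxyl on a five-membered carbocycle that also carries an acetyl group on C6. C8 migrates to the acetyl carbon C7, the ring grows to ring A, and A5 results.

- For: the shift is stereospecific, is helped by the C6 carbonyl entering the vinylogous ester, and delivers the C7 hydroxyl unprotected. In elegance it is at least the equal of the chosen plan.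
- Against: α-ketol shifts are equilibria and A5 is itself an α-ketol that can shift on under the same base. The configuration at C7 depends on the rotamer of the acetyl group in the transition state. The base meets the vinylogously acidic C8a–H and β-silyloxy groups. The precursor, a cyclopenta-fused pyran with a quaternary C6 stereocentre and the complete side chain, is as demanding as 16 and 27 together and is reached linearly.
- Comparison: the chosen strategy is convergent and sets every stereocentre by a well-understood model.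

Key step: step 19

Assumption: diketone 29 is taken to be a stronger carbon acid than ketone 27, so the enolate is used in twofold amount in step 19.

## Route

Step 1
Reactants: 1 (R)-4-benzyloxazolidin-2-one; 2 (E)-but-2-enoyl chloride
Product: 3 (R)-4-benzyl-3-[(E)-but-2-enoyl]oxazolidin-2-one
Conditions: n-BuLi, THF, −78 °C; then 2, −78 → 0 °C
Reagents that add atoms: none
Why: N-Acylation of the lithiated oxazolidinone by the acid chloride, the standard entry to Evans imides; no stereocentre is formed or touched.

Step 2
Reactants: 3 (R)-4-benzyl-3-[(E)-but-2-enoyl]oxazolidin-2-one; 4 2-methylprop-2-enal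
Product: 5 (R)-4-benzyl-3-[(2R,3R)-2-ethenyl-3-hydroxy-4-methylpent-4-enoyl]oxazolidin-2-one
Conditions: Bu2BOTf, Et3N, CH2Cl2, −78 → 0 °C; 4, −78 → 0 °C; then pH 7 buffer, MeOH, H2O2, 0 °C
Reagents that add atoms: none
Why: Evans syn aldol of the boron dienolate formed by γ-deprotonation of the crotonyl imide; reaction at the α-carbon through a Zimmerman–Traxler chair on the face away from the benzyl group should give the 2,3-syn adduct, so the (R)-auxiliary sets C8a and C8 together.

Step 3
Reactants: 5 (R)-4-benzyl-3-[(2R,3R)-2-ethenyl-3-hydroxy-4-methylpent-4-enoyl]oxazolidin-2-one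
Product: 6 (2S,3R)-2-ethenyl-4-methylpent-4-ene-1,3-diol
Conditions: LiBH4, MeOH (1 equiv), THF, 0 °C
Reagents that add atoms: none
Why: Reductive cleavage of the N-acyl oxazolidinone turns the imide carbonyl into the C1 hydroxymethyl group and returns auxiliary 1; the α-stereocentre is not enolised by the hydride.

Step 4
Reactants: 6 (2S,3R)-2-ethenyl-4-methylpent-4-ene-1,3-diol
Product: 7 (3R,4S)-2-methyl-4-{[(triethylsilyl)oxy]methyl}hexa-1,5-dien-3-ol
Conditions: Et3SiCl (1.05 equiv), imidazole, CH2Cl2, −78 → −30 °C
Reagents that add atoms: chlorotriethylsilane, CC[Si](Cl)(CC)CC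
Why: Chemoselective silylation of the primary over the hindered secondary allylic hydroxyl; the free C8 hydroxyl is kept as the chelating group for step 8.

Step 5
Reactants: 7 (3R,4S)-2-methyl-4-{[(triethylsilyl)oxy]methyl}hexa-1,5-dien-3-ol
Product: 8 (2S,3R)-3-hydroxy-4-oxo-2-{[(triethylsilyl)oxy]methyl}pentanal
Conditions: O3, CH2Cl2, −78 °C; PPh3, −78 °C → rt
Reagents that add atoms: ozone, [O-][O+]=O
Why: Ozonolysis cleaves both terminal alkenes in one operation, the isopropenyl group to the C7 methyl ketone and the vinyl group to the C4a aldehyde; the neutral reductive work-up should spare the β-hydroxy aldehyde from retro-aldol cleavage and C8a from epimerisation, and crude 8 is used at once.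

Step 6
Reactants: 8 (2S,3R)-3-hydroxy-4-oxo-2-{[(triethylsilyl)oxy]methyl}pentanal
Product: 9 (2S,3R)-3-hydroxy-4-oxo-2-{[(triethylsilyl)oxy]methyl}pentanoic acid
Conditions: NaClO2, NaH2PO4, 2-methylbut-2-ene, t-BuOH–H2O, 0 °C
Reagents that add atoms: sodium chlorite, [Na+].[O-]Cl=O
Why: Pinnick oxidation takes the aldehyde to the acid without touching the ketone, the free hydroxyl or the α-stereocentre; the short, cold contact with the phosphate buffer should be tolerated by the primary silyl ether.

Step 7
Reactants: 9 (2S,3R)-3-hydroxy-4-oxo-2-{[(triethylsilyl)oxy]methyl}pentanoic acid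
Product: 10 (2S,3R)-3-hydroxy-N-methoxy-N-methyl-4-oxo-2-{[(triethylsilyl)oxy]methyl}pentanamide
Conditions: MeNHOMe·HCl, EDC·HCl, HOBt, N-methylmorpholine, CH2Cl2, 0 °C → rt
Reagents that add atoms: N,O-dimethylhydroxylamine hydrochloride, CNOC.Cl
Why: Carbodiimide coupling to the Weinreb amide, an acyl donor that resists the organomagnesium reagent of step 8 at −78 °C and is not readily closed to a lactone by the C7 alkoxide formed there.

Step 8
Reactants: 10 (2S,3R)-3-hydroxy-N-methoxy-N-methyl-4-oxo-2-{[(triethylsilyl)oxy]methyl}pentanamide; 11 ethoxyethene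
Product: 13 (2S,3R,4S)-3,4-dihydroxy-N-methoxy-N,4-dimethyl-5-oxo-2-{[(triethylsilyl)oxy]methyl}hexanamide, via enol ether 12 (not isolated)
Conditions: 11, t-BuLi, THF, −78 → 0 °C; MgBr2·OEt2, −78 °C; 10 (0.33 equiv), THF, −78 °C; then 0.5 M HCl, THF, 0 °C
Reagents that add atoms: water, O
Why: Chelation-controlled carbonyl addition (Cram cyclic model) of an acetyl anion equivalent: the magnesium alkoxide of the C8 hydroxyl binds the ketone oxygen and the 1-ethoxyvinyl group should enter from the face of C8–H, anti to C8a, which sets C7 with O7 and O8 syn. The ketone reacts before the Weinreb amide at −78 °C, and dilute acid hydrolyses enol ether 12 to the methyl ketone (C6 and C5).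

Step 9
Reactants: 13 (2S,3R,4S)-3,4-dihydroxy-N-methoxy-N,4-dimethyl-5-oxo-2-{[(triethylsilyl)oxy]methyl}hexanamide
Product: 14 (2S,3R,4S)-N-methoxy-N,4-dimethyl-5-oxo-3,4-bis[(triethylsilyl)oxy]-2-{[(triethylsilyl)oxy]methyl}hexanamide
Conditions: Et3SiOTf (2.5 equiv), 2,6-lutidine, CH2Cl2, −78 → 0 °C
Reagents that add atoms: triethylsilyl trifluoromethanesulfonate, CC[Si](CC)(CC)OS(=O)(=O)C(F)(F)F
Why: Silylation of the secondary and the tertiary hydroxyl by the silyl triflate; with the weak base 2,6-lutidine the methyl ketone should not be converted to its silyl enol ether.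

Step 10
Reactants: 14 (2S,3R,4S)-N-methoxy-N,4-dimethyl-5-oxo-3,4-bis[(triethylsilyl)oxy]-2-{[(triethylsilyl)oxy]methyl}hexanamide
Product: 15 (4S,5R,6S)-4-methyl-4,5-bis[(triethylsilyl)oxy]-6-{[(triethylsilyl)oxy]methyl}cyclohexane-1,3-dione
Conditions: LiN(SiMe3)2 (2.2 equiv), THF, −78 → 0 °C; AcOH
Reagents that add atoms: none
Why: Intramolecular Claisen (Dieckmann-type) condensation: the ketone can enolise only at its methyl group because C7 is quaternary, and this enolate attacks the Weinreb amide in a 6-(enolendo)-exo-trig closure that forms C4a–C5. The dione is deprotonated as it forms, which should protect C8a from epimerisation.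

Step 11
Reactants: 15 (4S,5R,6S)-4-methyl-4,5-bis[(triethylsilyl)oxy]-6-{[(triethylsilyl)oxy]methyl}cyclohexane-1,3-dione
Product: 16 (4S,5R,6S)-3-chloro-6-methyl-5,6-bis[(triethylsilyl)oxy]-4-{[(triethylsilyl)oxy]methyl}cyclohex-2-en-1-one
Conditions: Ph3PCl2, Et3N, CH2Cl2, 0 °C → rt
Reagents that add atoms: dichlorotriphenylphosphorane, ClP(Cl)(c1ccccc1)(c1ccccc1)c1ccccc1
Why: Conversion of a cyclic 1,3-dione into its β-chloro enone through the enol phosphonium salt and addition–elimination of chloride. The less hindered enolate oxygen on C4a (next to tertiary C8a) should be activated in preference to the one on C6 (next to quaternary C7), so chlorine ends on C4a; the amine keeps the medium free of HCl for the primary silyl ether.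

Step 12
Reactants: 17 D-isoleucine
Product: 18 (2R,3R)-2-hydroxy-3-methylpentanoic acid
Conditions: NaNO2, 1 M H2SO4, H2O, 0 °C → rt
Reagents that add atoms: water, O
Why: Diazotisation of the α-amino acid; the carboxylate displaces nitrogen to an α-lactone that water opens, and the double inversion returns C4' with retention while C5' is untouched.

Step 13
Reactants: 18 (2R,3R)-2-hydroxy-3-methylpentanoic acid
Product: 19 (2R,3R)-2-hydroxy-N-methoxy-N,3-dimethylpentanamide
Conditions: MeNHOMe·HCl, EDC·HCl, HOBt, N-methylmorpholine, CH2Cl2, 0 °C → rt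
Reagents that add atoms: N,O-dimethylhydroxylamine hydrochloride, CNOC.Cl
Why: Carbodiimide coupling of the free α-hydroxy acid to its Weinreb amide; the active ester is formed under conditions that should not racemise C4'.

Step 14
Reactants: 19 (2R,3R)-2-hydroxy-N-methoxy-N,3-dimethylpentanamide; 20 methylmagnesium bromide
Product: 21 (3R,4R)-3-hydroxy-4-methylhexan-2-one
Conditions: 20 (3 equiv), THF, −20 → 0 °C; 1 M HCl, 0 °C
Reagents that add atoms: none
Why: Weinreb ketone synthesis; the first equivalent of Grignard reagent deprotonates the hydroxyl, and the chelated tetrahedral intermediate stops the addition at the ketone stage.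

Step 15
Reactants: 21 (3R,4R)-3-hydroxy-4-methylhexan-2-one; 22 ethenylmagnesium bromide
Product: 23 (3R,4R,5R)-3,5-dimethylhept-1-ene-3,4-diol
Conditions: 22 (3 equiv), THF, −78 → −40 °C; 1 M HCl, 0 °C
Reagents that add atoms: none
Why: Chelation-controlled Grignard addition (Cram cyclic model) to the α-hydroxy ketone: the magnesium alkoxide of the C4' hydroxyl binds the carbonyl oxygen and the vinyl group should attack from the side of C4'–H, away from the sec-butyl group, giving the 3',4'-syn diol with C3' (R).

Step 16
Reactants: 23 (3R,4R,5R)-3,5-dimethylhept-1-ene-3,4-diol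
Product: 24 (3R,4R,5R)-3,5-dimethyl-3,4-bis[(triethylsilyl)oxy]hept-1-ene
Conditions: Et3SiOTf (2.5 equiv), 2,6-lutidine, CH2Cl2, −78 → 0 °C
Reagents that add atoms: triethylsilyl trifluoromethanesulfonate, CC[Si](CC)(CC)OS(=O)(=O)C(F)(F)F
Why: Silylation of the secondary and the tertiary allylic hydroxyl by the silyl triflate under non-acidic conditions, so the tertiary allylic centre should not ionise.

Step 17
Reactants: 24 (3R,4R,5R)-3,5-dimethyl-3,4-bis[(triethylsilyl)oxy]hept-1-ene
Product: 25 (2S,3R,4R)-2,4-dimethyl-2,3-bis[(triethylsilyl)oxy]hexanal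
Conditions: O3, CH2Cl2, −78 °C; PPh3, −78 °C → rt
Reagents that add atoms: ozone, [O-][O+]=O
Why: Ozonolysis of the monosubstituted alkene unmasks C2' as an aldehyde that has no α-hydrogen, so C3' cannot epimerise.

Step 18
Reactants: 25 (2S,3R,4R)-2,4-dimethyl-2,3-bis[(triethylsilyl)oxy]hexanal; 26 1-(triphenylphosphoranylidene)propan-2-one
Product: 27 (3E,5R,6R,7R)-5,7-dimethyl-5,6-bis[(triethylsilyl)oxy]non-3-en-2-one
Conditions: toluene, 90 °C
Reagents that add atoms: none
Why: Wittig olefination with the stabilised acetonyl ylide should give the (E)-enone; the neutral conditions leave the α,β-bis(silyloxy) aldehyde intact.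

Step 19
Reactants: 27 (3E,5R,6R,7R)-5,7-dimethyl-5,6-bis[(triethylsilyl)oxy]non-3-en-2-one (2.2 equiv); 16 (4S,5R,6S)-3-chloro-6-methyl-5,6-bis[(triethylsilyl)oxy]-4-{[(triethylsilyl)oxy]methyl}cyclohex-2-en-1-one (1.0 equiv)
Product: 32 (7S,8R,8aS)-3-{(1E,3R,4R,5R)-3,5-dimethyl-3,4-bis[(triethylsilyl)oxy]hept-1-en-1-yl}-7-methyl-7,8-bis[(triethylsilyl)oxy]-1,7,8,8a-tetrahydro-6H-isochromen-6-one, via lithium enolate 28 (not isolated), via diketone 29 (not isolated), via hydroxy diketone 30 (not isolated), via hemiketal 31 (not isolated)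
Conditions: 27, LiN(SiMe3)2 (2.1 equiv), THF, −78 °C; 16, −78 → −30 °C; AcOH, −78 °C; then PPTS (cat.), MeOH–CH2Cl2, 0 °C → rt
Reagents that add atoms: none
Why: LiN(SiMe3)2 removes a proton from the methyl group of 27, its only enolisable position because C3' is quaternary, and gives the cross-conjugated lithium enolate 28. C4 of 28 adds to C4a, the β-carbon of chloro enone 16, and the halide leaves from the resulting ring enolate (addition–elimination; the closest known reaction type is the β-alkenylation of ketone enolates by 3-chlorocyclohex-2-enones), which forms C4–C4a and gives vinylogous 1,3-diketone 29. Since 29 is a much stronger carbon acid at C4 than 27, it is deprotonated by a second enolate, so 27 and the base are used in about twofold amount with no free amide left, and the regenerated 27 is recovered. Attack should be 1,4 because the C6 carbonyl is shielded by quaternary C7 and its silyl ether, and C8a–H should be spared because 28 is a weaker and bulkier base than the amide. After the acetic acid quench, PPTS in methanol should cleave only the primary silyl ether at C1, the four hindered secondary and tertiary ones staying, to give 30. The C1 hydroxyl of 30 adds to the C3 carbonyl in a 6-exo-trig closure to hemiketal 31, and acid-catalysed dehydration towards C4 forms O2–C3 as the enol ether and completes pyran ring B, the known cyclodehydration of δ-hydroxy ketones to dihydropyrans. The driving force is the doubly vinylogous ester O2–C3=C4–C4a=C5–C6=O of 32, the thermodynamic sink of this manifold. No stereocentre is formed; the step only has to preserve the six brought in by 16 and 27, which the low temperature, the absence of free amide and the mild acid should secure.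

Step 20
Reactants: 32 (7S,8R,8aS)-3-{(1E,3R,4R,5R)-3,5-dimethyl-3,4-bis[(triethylsilyl)oxy]hept-1-en-1-yl}-7-methyl-7,8-bis[(triethylsilyl)oxy]-1,7,8,8a-tetrahydro-6H-isochromen-6-one
Product: 33 (7S,8R,8aS)-3-[(1E,3R,4R,5R)-3,4-dihydroxy-3,5-dimethylhept-1-en-1-yl]-7,8-dihydroxy-7-methyl-1,7,8,8a-tetrahydro-6H-isochromen-6-one
Conditions: HF·pyridine, pyridine, THF, 0 °C → rt
Reagents that add atoms: none
Why: Fluoride-mediated cleavage of the four triethylsilyl ethers; the pyridine buffer should keep the medium too weakly acidic to hydrolyse the dienol ether or ionise the tertiary allylic alcohol, and too weakly basic to enolise C8a or start a retro-aldol at C6/C8.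

## Compound list

1 | (R)-4-benzyloxazolidin-2-one | O=C1N[C@H](Cc2ccccc2)CO1 | starting material
2 | (E)-but-2-enoyl chloride | C/C=C/C(Cl)=O | starting material
3 | (R)-4-benzyl-3-[(E)-but-2-enoyl]oxazolidin-2-one | C/C=C/C(=O)N1[C@H](Cc2ccccc2)COC1=O | intermediate
4 | 2-methylprop-2-enal (methacrolein) | CC(=C)C=O | starting material
5 | (R)-4-benzyl-3-[(2R,3R)-2-ethenyl-3-hydroxy-4-methylpent-4-enoyl]oxazolidin-2-one | C=C(C)[C@H](O)[C@@H](C=C)C(=O)N1[C@H](Cc2ccccc2)COC1=O | intermediate
6 | (2S,3R)-2-ethenyl-4-methylpent-4-ene-1,3-diol | C=C(C)[C@H](O)[C@@H](C=C)CO | intermediate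
7 | (3R,4S)-2-methyl-4-{[(triethylsilyl)oxy]methyl}hexa-1,5-dien-3-ol | C=C(C)[C@H](O)[C@@H](C=C)CO[Si](CC)(CC)CC | intermediate
8 | (2S,3R)-3-hydroxy-4-oxo-2-{[(triethylsilyl)oxy]methyl}pentanal | CC(=O)[C@H](O)[C@@H](C=O)CO[Si](CC)(CC)CC | intermediate
9 | (2S,3R)-3-hydroxy-4-oxo-2-{[(triethylsilyl)oxy]methyl}pentanoic acid | CC(=O)[C@H](O)[C@@H](C(=O)O)CO[Si](CC)(CC)CC | intermediate
10 | (2S,3R)-3-hydroxy-N-methoxy-N-methyl-4-oxo-2-{[(triethylsilyl)oxy]methyl}pentanamide | CC(=O)[C@H](O)[C@@H](C(=O)N(C)OC)CO[Si](CC)(CC)CC | intermediate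
11 | ethoxyethene (ethyl vinyl ether) | C=COCC | starting material
12 | (2S,3R,4S)-5-ethoxy-3,4-dihydroxy-N-methoxy-N,4-dimethyl-2-{[(triethylsilyl)oxy]methyl}hex-5-enamide | C=C(OCC)[C@@](C)(O)[C@H](O)[C@@H](C(=O)N(C)OC)CO[Si](CC)(CC)CC | intermediate (not isolated)
13 | (2S,3R,4S)-3,4-dihydroxy-N-methoxy-N,4-dimethyl-5-oxo-2-{[(triethylsilyl)oxy]methyl}hexanamide | CC(=O)[C@@](C)(O)[C@H](O)[C@@H](C(=O)N(C)OC)CO[Si](CC)(CC)CC | intermediate
14 | (2S,3R,4S)-N-methoxy-N,4-dimethyl-5-oxo-3,4-bis[(triethylsilyl)oxy]-2-{[(triethylsilyl)oxy]methyl}hexanamide | CC(=O)[C@@](C)(O[Si](CC)(CC)CC)[C@H](O[Si](CC)(CC)CC)[C@@H](C(=O)N(C)OC)CO[Si](CC)(CC)CC | intermediate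
15 | (4S,5R,6S)-4-methyl-4,5-bis[(triethylsilyl)oxy]-6-{[(triethylsilyl)oxy]methyl}cyclohexane-1,3-dione | O=C1CC(=O)[C@@](C)(O[Si](CC)(CC)CC)[C@H](O[Si](CC)(CC)CC)[C@@H]1CO[Si](CC)(CC)CC | intermediate
16 | (4S,5R,6S)-3-chloro-6-methyl-5,6-bis[(triethylsilyl)oxy]-4-{[(triethylsilyl)oxy]methyl}cyclohex-2-en-1-one | ClC1=CC(=O)[C@@](C)(O[Si](CC)(CC)CC)[C@H](O[Si](CC)(CC)CC)[C@@H]1CO[Si](CC)(CC)CC | intermediate
17 | D-isoleucine, (2R,3R)-2-amino-3-methylpentanoic acid | CC[C@@H](C)[C@@H](N)C(=O)O | starting material
18 | (2R,3R)-2-hydroxy-3-methylpentanoic acid | CC[C@@H](C)[C@@H](O)C(=O)O | intermediate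
19 | (2R,3R)-2-hydroxy-N-methoxy-N,3-dimethylpentanamide | CC[C@@H](C)[C@@H](O)C(=O)N(C)OC | intermediate
20 | methylmagnesium bromide | C[Mg]Br | starting material
21 | (3R,4R)-3-hydroxy-4-methylhexan-2-one | CC[C@@H](C)[C@@H](O)C(C)=O | intermediate
22 | ethenylmagnesium bromide (vinylmagnesium bromide) | C=C[Mg]Br | starting material
23 | (3R,4R,5R)-3,5-dimethylhept-1-ene-3,4-diol | CC[C@@H](C)[C@@H](O)[C@](C)(O)C=C | intermediate
24 | (3R,4R,5R)-3,5-dimethyl-3,4-bis[(triethylsilyl)oxy]hept-1-ene | CC[C@@H](C)[C@@H](O[Si](CC)(CC)CC)[C@](C)(O[Si](CC)(CC)CC)C=C | intermediate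
25 | (2S,3R,4R)-2,4-dimethyl-2,3-bis[(triethylsilyl)oxy]hexanal | CC[C@@H](C)[C@@H](O[Si](CC)(CC)CC)[C@](C)(O[Si](CC)(CC)CC)C=O | intermediate
26 | 1-(triphenylphosphoranylidene)propan-2-one | CC(=O)C=P(c1ccccc1)(c1ccccc1)c1ccccc1 | starting material
27 | (3E,5R,6R,7R)-5,7-dimethyl-5,6-bis[(triethylsilyl)oxy]non-3-en-2-one | CC[C@@H](C)[C@@H](O[Si](CC)(CC)CC)[C@](C)(O[Si](CC)(CC)CC)/C=C/C(C)=O | intermediate
28 | lithium (3E,5R,6R,7R)-5,7-dimethyl-5,6-bis[(triethylsilyl)oxy]nona-1,3-dien-2-olate | CC[C@@H](C)[C@@H](O[Si](CC)(CC)CC)[C@](C)(O[Si](CC)(CC)CC)/C=C/C(=C)O[Li] | intermediate (not isolated)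
29 | (4S,5R,6S)-3-{(3E,5R,6R,7R)-5,7-dimethyl-2-oxo-5,6-bis[(triethylsilyl)oxy]non-3-en-1-yl}-6-methyl-5,6-bis[(triethylsilyl)oxy]-4-{[(triethylsilyl)oxy]methyl}cyclohex-2-en-1-one | CC[C@@H](C)[C@@H](O[Si](CC)(CC)CC)[C@](C)(O[Si](CC)(CC)CC)/C=C/C(=O)CC1=CC(=O)[C@@](C)(O[Si](CC)(CC)CC)[C@H](O[Si](CC)(CC)CC)[C@@H]1CO[Si](CC)(CC)CC | intermediate (not isolated)
30 | (4S,5R,6S)-3-{(3E,5R,6R,7R)-5,7-dimethyl-2-oxo-5,6-bis[(triethylsilyl)oxy]non-3-en-1-yl}-4-(hydroxymethyl)-6-methyl-5,6-bis[(triethylsilyl)oxy]cyclohex-2-en-1-one | CC[C@@H](C)[C@@H](O[Si](CC)(CC)CC)[C@](C)(O[Si](CC)(CC)CC)/C=C/C(=O)CC1=CC(=O)[C@@](C)(O[Si](CC)(CC)CC)[C@H](O[Si](CC)(CC)CC)[C@@H]1CO | intermediate (not isolated)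
31 | (7S,8R,8aS)-3-{(1E,3R,4R,5R)-3,5-dimethyl-3,4-bis[(triethylsilyl)oxy]hept-1-en-1-yl}-3-hydroxy-7-methyl-7,8-bis[(triethylsilyl)oxy]-1,3,4,7,8,8a-hexahydro-6H-isochromen-6-one (both C3 epimers) | CC[C@@H](C)[C@@H](O[Si](CC)(CC)CC)[C@](C)(O[Si](CC)(CC)CC)/C=C/C1(O)CC2=CC(=O)[C@@](C)(O[Si](CC)(CC)CC)[C@H](O[Si](CC)(CC)CC)[C@@H]2CO1 | intermediate (not isolated)
32 | (7S,8R,8aS)-3-{(1E,3R,4R,5R)-3,5-dimethyl-3,4-bis[(triethylsilyl)oxy]hept-1-en-1-yl}-7-methyl-7,8-bis[(triethylsilyl)oxy]-1,7,8,8a-tetrahydro-6H-isochromen-6-one | CC[C@@H](C)[C@@H](O[Si](CC)(CC)CC)[C@](C)(O[Si](CC)(CC)CC)/C=C/C1=CC2=CC(=O)[C@@](C)(O[Si](CC)(CC)CC)[C@H](O[Si](CC)(CC)CC)[C@@H]2CO1 | intermediate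
33 | (7S,8R,8aS)-3-[(1E,3R,4R,5R)-3,4-dihydroxy-3,5-dimethylhept-1-en-1-yl]-7,8-dihydroxy-7-methyl-1,7,8,8a-tetrahydro-6H-isochromen-6-one | CC[C@@H](C)[C@@H](O)[C@](C)(O)/C=C/C1=CC2=CC(=O)[C@@](C)(O)[C@H](O)[C@@H]2CO1 | target

## Step count and least certain steps

Total: 20 steps. Longest linear sequence: 13 steps (steps 1–11, 19 and 20); the side chain takes steps 12–18.

**Step 19 (key step).** Several processes could erode it:
- incomplete conversion if proton transfer from diketone 29 outruns the addition;
- 1,2-attack at C6 or O-alkenylation of the enolate;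
- removal of C8a–H in 16 followed by loss of a β-silyloxy group;
- loss of more than the primary silyl ether, or a stalled dehydration, in the acid phase.

Fallback, from 16 and 25, back at 29: the dianion of dimethyl (2-oxopropyl)phosphonate (NaH, then n-BuLi, THF, 0 °C) carries its own second basic site. Its terminal carbon should add to C4a of 16 with loss of chloride to give the ring A β-keto phosphonate F1. A Horner–Wadsworth–Emmons reaction of F1 with aldehyde 25 (Ba(OH)2, wet THF) then builds the (E)-C1'=C2' bond and gives 29, which is taken through the PPTS/MeOH treatment to 32.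

**Step 11.** Activation of the two enolate oxygens of 15 may be poorly regioselective, because only the difference between a quaternary and a tertiary neighbour separates them. Fallback, from 15, back at 29: the isomer mixture is used convergently. The regioisomeric chloro enone F2 (chlorine on C6, carbonyl on C4a) should react with enolate 28 by 1,2-addition at its unhindered C4a carbonyl to give the tertiary allylic alcohol F3. Dilute acid hydrolyses this vinylogous acid chloride with allylic transposition (Stork–Danheiser type) to the same diketone 29. Both isomers therefore lead to 29, one by addition–elimination and one by addition–transposition.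

**Step 8.** Facial selectivity may be poor if magnesium is held by the amide and not by the ketone oxygen; the amide may be attacked; the C7 alkoxide may lactonise. Fallback, from 10, back at 13:
- the C8 hydroxyl is converted (BnOCH2Cl, i-Pr2NEt, CH2Cl2) into the (benzyloxy)methyl ether F4, a stronger and unambiguous chelating group;
- ethynylmagnesium bromide (THF, −78 °C) adds under ether chelation to give the propargylic alcohol F5;
- hydration with Ph3PAuNTf2 (cat.) in aqueous methanol gives the methyl ketone F6;
- hydrogenolysis (H2, Pd/C, EtOAc) returns 13.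

**Step 10.** The amide enolate may lose a β-silanolate, C8a may epimerise, or the hindered enolate may acylate slowly. Fallback, from 14, back at 15: the amide is reduced with Cp2Zr(H)Cl (THF, rt) to the keto aldehyde F7. The far more electrophilic aldehyde should allow ring closure by intramolecular aldol addition at −78 °C (LiN(SiMe3)2, 1.05 equiv) to the β-hydroxy ketone F8, which Dess–Martin periodinane oxidises to 15.

Further compounds
F1 | step 19 | dimethyl (3-{(4S,5R,6S)-4-methyl-3-oxo-4,5-bis[(triethylsilyl)oxy]-6-{[(triethylsilyl)oxy]methyl}cyclohex-1-en-1-yl}-2-oxopropyl)phosphonate | COP(=O)(OC)CC(=O)CC1=CC(=O)[C@@](C)(O[Si](CC)(CC)CC)[C@H](O[Si](CC)(CC)CC)[C@@H]1CO[Si](CC)(CC)CC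
F2 | step 11 | (4S,5R,6S)-3-chloro-4-methyl-4,5-bis[(triethylsilyl)oxy]-6-{[(triethylsilyl)oxy]methyl}cyclohex-2-en-1-one | O=C1C=C(Cl)[C@@](C)(O[Si](CC)(CC)CC)[C@H](O[Si](CC)(CC)CC)[C@@H]1CO[Si](CC)(CC)CC
F3 | step 11 | (3E,5R,6R,7R)-1-{(4S,5R,6S)-3-chloro-1-hydroxy-4-methyl-4,5-bis[(triethylsilyl)oxy]-6-{[(triethylsilyl)oxy]methyl}cyclohex-2-en-1-yl}-5,7-dimethyl-5,6-bis[(triethylsilyl)oxy]non-3-en-2-one (both carbinol epimers) | CC[C@@H](C)[C@@H](O[Si](CC)(CC)CC)[C@](C)(O[Si](CC)(CC)CC)/C=C/C(=O)CC1(O)C=C(Cl)[C@@](C)(O[Si](CC)(CC)CC)[C@H](O[Si](CC)(CC)CC)[C@@H]1CO[Si](CC)(CC)CC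
F4 | step 8 | (2S,3R)-3-[(benzyloxy)methoxy]-N-methoxy-N-methyl-4-oxo-2-{[(triethylsilyl)oxy]methyl}pentanamide | CC(=O)[C@H](OCOCc1ccccc1)[C@@H](C(=O)N(C)OC)CO[Si](CC)(CC)CC
F5 | step 8 | (2S,3R,4R)-3-[(benzyloxy)methoxy]-4-hydroxy-N-methoxy-N,4-dimethyl-2-{[(triethylsilyl)oxy]methyl}hex-5-ynamide | C#C[C@@](C)(O)[C@H](OCOCc1ccccc1)[C@@H](C(=O)N(C)OC)CO[Si](CC)(CC)CC
F6 | step 8 | (2S,3R,4S)-3-[(benzyloxy)methoxy]-4-hydroxy-N-methoxy-N,4-dimethyl-5-oxo-2-{[(triethylsilyl)oxy]methyl}hexanamide | CC(=O)[C@@](C)(O)[C@H](OCOCc1ccccc1)[C@@H](C(=O)N(C)OC)CO[Si](CC)(CC)CC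
F7 | step 10 | (2S,3R,4S)-4-methyl-5-oxo-3,4-bis[(triethylsilyl)oxy]-2-{[(triethylsilyl)oxy]methyl}hexanal | CC(=O)[C@@](C)(O[Si](CC)(CC)CC)[C@H](O[Si](CC)(CC)CC)[C@@H](C=O)CO[Si](CC)(CC)CC
F8 | step 10 | (2S,3R,4R)-5-hydroxy-2-methyl-2,3-bis[(triethylsilyl)oxy]-4-{[(triethylsilyl)oxy]methyl}cyclohexan-1-one (both C5 epimers) | OC1CC(=O)[C@@](C)(O[Si](CC)(CC)CC)[C@H](O[Si](CC)(CC)CC)[C@@H]1CO[Si](CC)(CC)CC
A1 | alternative 1 | ring A fused isoxazoline with C6/C7 acetonide and C8 tert-butyldimethylsilyl ether | N1=C2C[C@@H](OC3(C)C)[C@@](C)(O3)[C@H](O[Si](C)(C)C(C)(C)C)[C@@H]2CO1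
A2 | alternative 1 | open-chain aldoxime with C6/C7 acetonide, C8 tert-butyldimethylsilyl ether and C8a=C1 vinyl group | ON=CC[C@@H](OC1(C)C)[C@@](C)(O1)[C@H](O[Si](C)(C)C(C)(C)C)C=C
A3 | alternative 2 | protected target with C8 triethylsilyl ether, side-chain acetonide and free C7 hydroxyl | CC[C@@H](C)[C@@H](OC1(C)C)[C@](C)(O1)/C=C/C2=CC3=CC(=O)[C@@](C)(O)[C@H](O[Si](CC)(CC)CC)[C@@H]3CO2
A4 | alternative 2 | ring B keto aldehyde with C6 aldehyde and C7 methyl ketone | CC[C@@H](C)[C@@H](OC1(C)C)[C@](C)(O1)/C=C/C2=C/C(=C/C=O)[C@H]([C@@H](O[Si](CC)(CC)CC)C(C)=O)CO2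
A5 | alternative 3 | tris-silylated target with C3'/C4' triethylsilyl ethers, C8 tert-butyldimethylsilyl ether and free C7 hydroxyl | CC[C@@H](C)[C@@H](O[Si](CC)(CC)CC)[C@](C)(O[Si](CC)(CC)CC)/C=C/C1=CC2=CC(=O)[C@@](C)(O)[C@H](O[Si](C)(C)C(C)(C)C)[C@@H]2CO1
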